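Assumption: locants C1–C15 are the elemane numbering of the target (C1=C2 vinyl and C14H2OAc on C10; C9H2; C8–OAc; C7; C11(=C13H2)–C12 lactone carbonyl; C6–O; C5; C4(=C3H2)–C15HO), and compound 1 is bought (it is made from L-glutamic acid).

**Retrosynthetic overview**
- The target comes from the 8,14-diacetate by late allylic oxidation of the C5 isopropenyl group (C15). The C13 methylene is added to a plain trans γ-lactone.
- The cyclohexane is closed at C6–C7 by a SmI2 ketyl–enoate 6-exo cyclisation, and the 6,12-lactone forms in the same step.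
- The key C5–C10 bond (quaternary C10 with its vinyl group, plus C5) comes from an Ireland–Claisen [3,3] rearrangement of a 3-methylbut-3-enoate on an E-alkylidene lactone.
- The template is (S)-γ-(trityloxymethyl)butyrolactone. It supplies C7–C10 and C14, and its C8 stereocentre controls all the others.
- Ring order: bought γ-lactone (sacrificed), then a transient C6/C14 γ-lactone and lactol, then the cyclohexane, then the 6,12-γ-lactone.

**Step 1**
Reactants: 1 (S)-5-[(trityloxy)methyl]dihydrofuran-2(3H)-one; 2 (tert-butyldimethylsilyloxy)acetaldehyde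
Product: 5 (S,E)-3-[2-(tert-butyldimethylsilyloxy)ethylidene]-5-[(trityloxy)methyl]dihydrofuran-2(3H)-one, via lithium aldolate 3 (not isolated), via aldol mesylate 4 (not isolated)
Conditions: LDA, THF, −78 °C; 2; MsCl, −78 to 0 °C; DBU, 0 °C to rt
Reagents that add atoms: none
Why: Aldol addition of the lactone enolate followed by E1cB loss of mesylate (aldol condensation) gives the thermodynamically preferred E-alkylidene lactone, leaves C8 untouched and creates no lasting stereocentre.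

**Step 2**
Reactants: 5 (S,E)-3-[2-(tert-butyldimethylsilyloxy)ethylidene]-5-[(trityloxy)methyl]dihydrofuran-2(3H)-one
Product: 6 (S,E)-3-(2-hydroxyethylidene)-5-[(trityloxy)methyl]dihydrofuran-2(3H)-one
Conditions: Et3N·3HF, MeCN, rt
Reagents that add atoms: none
Why: Near-neutral fluoride desilylation removes the primary allylic TBS ether and spares the trityl ether and the Michael-acceptor lactone.

**Step 3**
Reactants: 6 (S,E)-3-(2-hydroxyethylidene)-5-[(trityloxy)methyl]dihydrofuran-2(3H)-one; 7 3-methylbut-3-enoic acid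
Product: 8 (E)-2-[(S)-2-oxo-5-(trityloxymethyl)dihydrofuran-3(2H)-ylidene]ethyl 3-methylbut-3-enoate
Conditions: DCC, DMAP (5 mol %), CH2Cl2, −10 °C
Reagents that add atoms: none
Why: Steglich esterification of the primary allylic alcohol at low temperature avoids conjugation of the β,γ-unsaturated acid.

**Step 4 (key step)**
Reactants: 8 (E)-2-[(S)-2-oxo-5-(trityloxymethyl)dihydrofuran-3(2H)-ylidene]ethyl 3-methylbut-3-enoate
Product: 11 (S)-3-methyl-2-[(3R,5S)-2-oxo-5-(trityloxymethyl)-3-vinyltetrahydrofuran-3-yl]but-3-enoic acid, via Z-silyl ketene acetal 9 (not isolated), via trimethylsilyl ester 10 (not isolated)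
Conditions: KHMDS, TMSCl, toluene–THF, −78 °C; then 50 °C; aq. citric acid
Reagents that add atoms: none
Why: In this Ireland–Claisen [3,3] rearrangement the doubly activated ester α-H is removed selectively, the chair transition state forms C5–C10 on the lactone face anti to the C8 CH2OTr group (setting quaternary C10 and releasing the vinyl group), and the E-alkylidene/Z-ketene acetal pairing sets C5.

**Step 5**
Reactants: 11 (S)-3-methyl-2-[(3R,5S)-2-oxo-5-(trityloxymethyl)-3-vinyltetrahydrofuran-3-yl]but-3-enoic acid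
Product: 13 (3S,4R)-4-[(S)-2-hydroxy-3-(trityloxy)propyl]-3-(prop-1-en-2-yl)-4-vinyldihydrofuran-2(3H)-one, via dihydroxy acid 12 (not isolated)
Conditions: LiEt3BH (3.3 equiv), THF, 0 °C to rt; AcOH; PPTS (cat.), CH2Cl2, rt
Reagents that add atoms: none
Why: In this chemoselective hydride reduction the first equivalent makes the inert lithium carboxylate, the lactone goes to the C14/C8 diol, and acid-catalysed γ-lactonisation of C14–OH onto C6 separates C6, C14 and C8 without touching a stereocentre.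

**Step 6**
Reactants: 13 (3S,4R)-4-[(S)-2-hydroxy-3-(trityloxy)propyl]-3-(prop-1-en-2-yl)-4-vinyldihydrofuran-2(3H)-one
Product: 14 (3S,4R)-4-[(S)-2-(tert-butyldimethylsilyloxy)-3-(trityloxy)propyl]-3-(prop-1-en-2-yl)-4-vinyldihydrofuran-2(3H)-one
Conditions: TBSOTf, 2,6-lutidine, CH2Cl2, 0 °C
Reagents that add atoms: tert-butyldimethylsilyl triflate, CC(C)(C)[Si](C)(C)OS(=O)(=O)C(F)(F)F
Why: Silyl ether protection of C8–OH keeps it from competing for the C12 carboxyl later and makes it a poor leaving group.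

**Step 7**
Reactants: 14 (3S,4R)-4-[(S)-2-(tert-butyldimethylsilyloxy)-3-(trityloxy)propyl]-3-(prop-1-en-2-yl)-4-vinyldihydrofuran-2(3H)-one
Product: 16 (S)-2-(tert-butyldimethylsilyloxy)-3-[(3R,4S)-5-methoxy-4-(prop-1-en-2-yl)-3-vinyltetrahydrofuran-3-yl]propan-1-ol (anomers), via lactol 15 (not isolated)
Conditions: DIBAL-H, CH2Cl2, −78 °C; Rochelle salt; crude, CSA (10 mol %), MeOH–CH2Cl2, 0 °C
Reagents that add atoms: methanol, CO
Why: DIBAL half-reduction brings C6 to the aldehyde level as a lactol, and acidic methanol then masks it as the methyl acetal (Fischer-type acetalisation) and solvolyses the trityl ether faster than the secondary TBS ether.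

**Step 8**
Reactants: 16 (S)-2-(tert-butyldimethylsilyloxy)-3-[(3R,4S)-5-methoxy-4-(prop-1-en-2-yl)-3-vinyltetrahydrofuran-3-yl]propan-1-ol; 17 methyl (triphenylphosphoranylidene)acetate
Product: 19 methyl (S,E)-4-(tert-butyldimethylsilyloxy)-5-[(3R,4S)-5-methoxy-4-(prop-1-en-2-yl)-3-vinyltetrahydrofuran-3-yl]pent-2-enoate, via silyloxy aldehyde 18 (not isolated)
Conditions: DMP, CH2Cl2, rt; then 17, rt
Reagents that add atoms: none
Why: One-pot Dess–Martin oxidation and Wittig olefination with a stabilised ylide traps the epimerisable α-silyloxy aldehyde at once and gives the E-enoate that carries C11 and C12.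

**Step 9**
Reactants: 19 methyl (S,E)-4-(tert-butyldimethylsilyloxy)-5-[(3R,4S)-5-methoxy-4-(prop-1-en-2-yl)-3-vinyltetrahydrofuran-3-yl]pent-2-enoate
Product: 20 methyl (S,E)-4-(tert-butyldimethylsilyloxy)-5-[(3R,4S)-5-hydroxy-4-(prop-1-en-2-yl)-3-vinyltetrahydrofuran-3-yl]pent-2-enoate (lactol)
Conditions: AcOH–THF–H2O (3:1:1), 40 °C
Reagents that add atoms: water, O
Why: Mild acetal hydrolysis works because 2-methoxytetrahydrofurans hydrolyse far faster than a secondary TBS ether or the enoate.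

**Step 10**
Reactants: 20 methyl (S,E)-4-(tert-butyldimethylsilyloxy)-5-[(3R,4S)-5-hydroxy-4-(prop-1-en-2-yl)-3-vinyltetrahydrofuran-3-yl]pent-2-enoate
Product: 22 8α-(tert-butyldimethylsilyloxy)-14-hydroxy-13-norelema-1,3-dien-6α,12-olide (5αH; 6βH; 7αH; C10 vinyl α; CH2OH β), via hydroxy ester 21 (not isolated)
Conditions: SmI2 (3 equiv), MeOH (4 equiv), THF, 0.01 M, 0 °C to rt; PPTS, benzene, 50 °C
Reagents that add atoms: none
Why: In this SmI2 ketyl–olefin 6-exo-trig cyclisation the lactol reacts through its hydroxy-aldehyde form, and a Sm-chelated chair with the C5 isopropenyl, C8–OTBS, ketyl oxygen and acrylate arm all equatorial sets C6 (O α) and C7 (C11 β) trans before the C6 alkoxide lactonises.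

**Step 11**
Reactants: 22 8α-(tert-butyldimethylsilyloxy)-14-hydroxy-13-norelema-1,3-dien-6α,12-olide
Product: 25 8α-(tert-butyldimethylsilyloxy)-14-hydroxyelema-1,3,11(13)-trien-6α,12-olide, via Mannich base 23 (not isolated), via methiodide salt 24 (not isolated)
Conditions: LDA (2.3 equiv), THF, −78 °C; CH2=NMe2+ I−; crude, MeI, MeOH; aq. NaHCO3–CH2Cl2
Reagents that add atoms: Eschenmoser's salt, C=[N+](C)C.[I-]
Why: Eschenmoser α-methylenation (Mannich reaction, quaternisation, Hofmann-type elimination) turns C11 into an sp2 centre, and the enolate has no β-leaving group.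

**Step 12**
Reactants: 25 8α-(tert-butyldimethylsilyloxy)-14-hydroxyelema-1,3,11(13)-trien-6α,12-olide
Product: 27 8α,14-diacetoxyelema-1,3,11(13)-trien-6α,12-olide, via diol 26 (not isolated)
Conditions: HF·pyridine, THF, 0 °C to rt; then Ac2O, pyridine, DMAP (cat.)
Reagents that add atoms: acetic anhydride, CC(=O)OC(C)=O
Why: Acidic fluoride desilylation avoids translactonisation, and the same flask then acetylates both free hydroxyl groups with retention at C8.

**Step 13**
Reactants: 27 8α,14-diacetoxyelema-1,3,11(13)-trien-6α,12-olide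
Product: 29 8α,14-diacetoxy-15-oxoelema-1,3,11(13)-trien-6α,12-olide (target; 5R,6R,7R,8S,10R), via allylic alcohol 28 (not isolated)
Conditions: SeO2 (0.3 equiv), t-BuOOH, CH2Cl2, rt; crude, DMP, CH2Cl2, rt
Reagents that add atoms: tert-butyl hydroperoxide, CC(C)(C)OO
Why: Sharpless SeO2/TBHP allylic oxidation (ene reaction then [2,3] shift) attacks the only electron-rich alkene with an accessible allylic CH3, because the vinyl group has no allylic H and the lactone methylene is electron-poor, and Dess–Martin oxidation completes the enal without touching a stereocentre.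

**Compound list**
1 | (S)-5-[(trityloxy)methyl]dihydrofuran-2(3H)-one | O=C1CC[C@@H](COC(c2ccccc2)(c2ccccc2)c2ccccc2)O1 | starting material
2 | (tert-butyldimethylsilyloxy)acetaldehyde | CC(C)(C)[Si](C)(C)OCC=O | starting material
3 | lithium aldolate (C1 and C10 epimers) | [Li+].[O-]C(CO[Si](C)(C)C(C)(C)C)C1C[C@@H](COC(c2ccccc2)(c2ccccc2)c2ccccc2)OC1=O | intermediate
4 | aldol mesylate | CS(=O)(=O)OC(CO[Si](C)(C)C(C)(C)C)C1C[C@@H](COC(c2ccccc2)(c2ccccc2)c2ccccc2)OC1=O | intermediate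
5 | (S,E)-3-[2-(TBSO)ethylidene]-5-[(trityloxy)methyl]dihydrofuran-2(3H)-one | CC(C)(C)[Si](C)(C)OC/C=C1\C[C@@H](COC(c2ccccc2)(c2ccccc2)c2ccccc2)OC1=O | intermediate
6 | (S,E)-3-(2-hydroxyethylidene)-5-[(trityloxy)methyl]dihydrofuran-2(3H)-one | OC/C=C1\C[C@@H](COC(c2ccccc2)(c2ccccc2)c2ccccc2)OC1=O | intermediate
7 | 3-methylbut-3-enoic acid | C=C(C)CC(=O)O | starting material
8 | (E)-2-[(S)-2-oxo-5-(trityloxymethyl)dihydrofuran-3(2H)-ylidene]ethyl 3-methylbut-3-enoate | C=C(C)CC(=O)OC/C=C1\C[C@@H](COC(c2ccccc2)(c2ccccc2)c2ccccc2)OC1=O | intermediate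
9 | Z-trimethylsilyl ketene acetal of 8 | C=C(C)/C=C(\O[Si](C)(C)C)OC/C=C1\C[C@@H](COC(c2ccccc2)(c2ccccc2)c2ccccc2)OC1=O | intermediate
10 | trimethylsilyl ester of 11 | C=C[C@]1(C[C@@H](COC(c2ccccc2)(c2ccccc2)c2ccccc2)OC1=O)[C@H](C(C)=C)C(=O)O[Si](C)(C)C | intermediate
11 | (S)-3-methyl-2-[(3R,5S)-2-oxo-5-(trityloxymethyl)-3-vinyltetrahydrofuran-3-yl]but-3-enoic acid | C=C[C@]1(C[C@@H](COC(c2ccccc2)(c2ccccc2)c2ccccc2)OC1=O)[C@H](C(C)=C)C(=O)O | intermediate
12 | dihydroxy acid (C14H2OH, C8–OH, C6OOH) | C=C[C@](CO)(C[C@H](O)COC(c1ccccc1)(c1ccccc1)c1ccccc1)[C@H](C(C)=C)C(=O)O | intermediate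
13 | (3S,4R)-4-[(S)-2-hydroxy-3-(trityloxy)propyl]-3-(prop-1-en-2-yl)-4-vinyldihydrofuran-2(3H)-one | C=C[C@@]1(C[C@H](O)COC(c2ccccc2)(c2ccccc2)c2ccccc2)COC(=O)[C@H]1C(C)=C | intermediate
14 | TBS ether of 13 | C=C[C@@]1(C[C@H](O[Si](C)(C)C(C)(C)C)COC(c2ccccc2)(c2ccccc2)c2ccccc2)COC(=O)[C@H]1C(C)=C | intermediate
15 | lactol from 14 | C=C[C@@]1(C[C@H](O[Si](C)(C)C(C)(C)C)COC(c2ccccc2)(c2ccccc2)c2ccccc2)COC(O)[C@H]1C(C)=C | intermediate
16 | (S)-2-(TBSO)-3-[(3R,4S)-5-methoxy-4-(prop-1-en-2-yl)-3-vinyltetrahydrofuran-3-yl]propan-1-ol | C=C[C@@]1(C[C@H](O[Si](C)(C)C(C)(C)C)CO)COC(OC)[C@H]1C(C)=C | intermediate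
17 | methyl (triphenylphosphoranylidene)acetate | COC(=O)C=P(c1ccccc1)(c1ccccc1)c1ccccc1 | starting material
18 | α-silyloxy aldehyde from 16 | C=C[C@@]1(C[C@H](O[Si](C)(C)C(C)(C)C)C=O)COC(OC)[C@H]1C(C)=C | intermediate
19 | methyl (S,E)-4-(TBSO)-5-[(3R,4S)-5-methoxy-4-(prop-1-en-2-yl)-3-vinyltetrahydrofuran-3-yl]pent-2-enoate | C=C[C@@]1(C[C@H](O[Si](C)(C)C(C)(C)C)/C=C/C(=O)OC)COC(OC)[C@H]1C(C)=C | intermediate
20 | lactol enoate | C=C[C@@]1(C[C@H](O[Si](C)(C)C(C)(C)C)/C=C/C(=O)OC)COC(O)[C@H]1C(C)=C | intermediate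
21 | cyclised hydroxy ester | C=C[C@]1(CO)C[C@H](O[Si](C)(C)C(C)(C)C)[C@@H](CC(=O)OC)[C@H](O)[C@H]1C(C)=C | intermediate
22 | 8α-(TBSO)-14-hydroxy-13-norelema-1,3-dien-6α,12-olide | C=C[C@]1(CO)C[C@H](O[Si](C)(C)C(C)(C)C)[C@H]2CC(=O)O[C@@H]2[C@H]1C(C)=C | intermediate
23 | 13-(dimethylamino) Mannich base | C=C[C@]1(CO)C[C@H](O[Si](C)(C)C(C)(C)C)[C@H]2C(CN(C)C)C(=O)O[C@@H]2[C@H]1C(C)=C | intermediate
24 | methiodide of 23 | C=C[C@]1(CO)C[C@H](O[Si](C)(C)C(C)(C)C)[C@H]2C(C[N+](C)(C)C)C(=O)O[C@@H]2[C@H]1C(C)=C.[I-] | intermediate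
25 | 8α-(TBSO)-14-hydroxyelema-1,3,11(13)-trien-6α,12-olide | C=C[C@]1(CO)C[C@H](O[Si](C)(C)C(C)(C)C)[C@H]2C(=C)C(=O)O[C@@H]2[C@H]1C(C)=C | intermediate
26 | 8α,14-dihydroxyelema-1,3,11(13)-trien-6α,12-olide | C=C[C@]1(CO)C[C@H](O)[C@H]2C(=C)C(=O)O[C@@H]2[C@H]1C(C)=C | intermediate
27 | 8α,14-diacetoxyelema-1,3,11(13)-trien-6α,12-olide | C=C[C@]1(COC(C)=O)C[C@H](OC(C)=O)[C@H]2C(=C)C(=O)O[C@@H]2[C@H]1C(C)=C | intermediate
28 | 8α,14-diacetoxy-15-hydroxyelema-1,3,11(13)-trien-6α,12-olide | C=C[C@]1(COC(C)=O)C[C@H](OC(C)=O)[C@H]2C(=C)C(=O)O[C@@H]2[C@H]1C(=C)CO | intermediate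
29 | 8α,14-diacetoxy-15-oxoelema-1,3,11(13)-trien-6α,12-olide | C=C[C@]1(COC(C)=O)C[C@H](OC(C)=O)[C@H]2C(=C)C(=O)O[C@@H]2[C@H]1C(=C)C=O | target

**Totals**
Total step count: 13. Longest linear sequence: 13 (from 1).

**The three steps most likely to fail**

**Step 4 (Ireland–Claisen).** The risks are a hindered, electron-poor allyl terminus, the ketene acetal geometry and the face selectivity. A wrong C5 epimer can still be equilibrated with DBU at 13, where isopropenyl trans to the large C10 side chain is the stable isomer.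

The fallback sets out from 1 and rejoins at 14. It builds the quaternary centre by enolate chemistry:
- Pd-catalysed α-vinylation of 1 (LiHMDS, vinyl bromide, Pd2(dba)3/P(t-Bu)3) gives the α-vinyl lactone F1.
- Its dienolate (LDA, DMPU) is alkylated at Cα with tert-butyl bromoacetate on the face anti to CH2OTr, giving the quaternary lactone ester F2.
- LiBH4 reduces only the lactone, and the freed primary alkoxide closes on the tert-butyl ester to give the isopropenyl-free γ-lactone F3.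
- TBSOTf gives its silyl ether F4.
- Pd-catalysed α-alkenylation of the lithium enolate of F4 with 2-bromopropene places the isopropenyl group trans to the large C10 side chain and gives 14.

**Step 10 (SmI2 closure).** The risks are the low concentration of open aldehyde in the lactol, the trans/cis ratio and sluggish lactonisation.

The fallback sets out from 16 and rejoins at 26. Compound 16 is oxidised as in step 8 to 18, which is olefinated with methyl 2-(dimethoxyphosphoryl)-3-(trimethylsilyl)propanoate (NaH, THF) to give the β-(methoxycarbonyl)allylsilane F5. Aqueous acetic acid gives the lactol allylsilane F6. TBAF then triggers an intramolecular Hosomi–Sakurai-type addition of C7 to the C6 aldehyde. This step installs the C13 methylene directly, lactonises and removes the TBS group, giving 26.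

**Step 13 (SeO2 oxidation).** The risks are competing attack at the tertiary C5–H, over-oxidation and a low conversion.

The fallback sets out from 27 and rejoins at 29. Ene-type allylic chlorination (NaOCl, AcOH, CH2Cl2, 0 °C) gives the 15-chloride F7. Oxidation of F7 with N-methylmorpholine N-oxide (Kornblum-type, MeCN, rt) gives 29.

**Further compounds**
F1 | step 4 | (5S)-5-[(trityloxy)methyl]-3-vinyldihydrofuran-2(3H)-one | C=CC1C[C@@H](COC(c2ccccc2)(c2ccccc2)c2ccccc2)OC1=O
F2 | step 4 | tert-butyl 2-[(3S,5S)-2-oxo-5-(trityloxymethyl)-3-vinyltetrahydrofuran-3-yl]acetate | C=C[C@]1(C[C@@H](COC(c2ccccc2)(c2ccccc2)c2ccccc2)OC1=O)CC(=O)OC(C)(C)C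
F3 | step 4 | (S)-4-[(S)-2-hydroxy-3-(trityloxy)propyl]-4-vinyldihydrofuran-2(3H)-one | C=C[C@@]1(C[C@H](O)COC(c2ccccc2)(c2ccccc2)c2ccccc2)COC(=O)C1
F4 | step 4 | (S)-4-[(S)-2-(tert-butyldimethylsilyloxy)-3-(trityloxy)propyl]-4-vinyldihydrofuran-2(3H)-one | C=C[C@@]1(C[C@H](O[Si](C)(C)C(C)(C)C)COC(c2ccccc2)(c2ccccc2)c2ccccc2)COC(=O)C1
F5 | step 10 | methyl (S)-4-(tert-butyldimethylsilyloxy)-5-[(3R,4S)-5-methoxy-4-(prop-1-en-2-yl)-3-vinyltetrahydrofuran-3-yl]-2-[(trimethylsilyl)methyl]pent-2-enoate | C=C[C@@]1(C[C@H](O[Si](C)(C)C(C)(C)C)C=C(C[Si](C)(C)C)C(=O)OC)COC(OC)[C@H]1C(C)=C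
F6 | step 10 | lactol of F5 | C=C[C@@]1(C[C@H](O[Si](C)(C)C(C)(C)C)C=C(C[Si](C)(C)C)C(=O)OC)COC(O)[C@H]1C(C)=C
F7 | step 13 | 8α,14-diacetoxy-15-chloroelema-1,3,11(13)-trien-6α,12-olide | C=C[C@]1(COC(C)=O)C[C@H](OC(C)=O)[C@H]2C(=C)C(=O)O[C@@H]2[C@H]1C(=C)CCl
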